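**Retrosynthetic overview**

1. The target is 4'-O-methylcupressuflavone: unit 1 (the 4-methoxyphenyl flavone) and unit 2 (apigenin) joined C8–C8. The strategy rests on ring A of unit 1, a phloroglucinol ring whose C8 carries unit 2 between the oxygen-bearing C7 and C8a, with the third oxygen at C5 para to C8.
2. Last disconnections, ring C of unit 1: O1–C2 (cyclodehydration), C2–C3 (enolate aroylation with 4-methoxybenzoyl chloride), C4–C4a (ortho-acetylation beside the C8a hydroxyl).
3. Key disconnection, ring A of unit 1: 3-ethoxycyclobutenone plus the 8-(silyloxyethynyl)flavone of unit 2. C8–C8a and C6–C7 come from the ketene–alkyne [2+2] event and C4a–C8a from 6π closure, so the hindered biaryl bond is the former aryl–alkyne bond.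
4. The ynol silyl ether comes from apigenin: benzylation, C8 iodination, Sonogashira coupling, desilylation, acetylide oxidation and O-silylation.
5. Ring order: rings A, B, C of unit 2 are bought as apigenin; ring A of unit 1 forms in step 6; ring C of unit 1 forms in step 9; ring B of unit 1 arrives with the acid chloride.

Key step: step 6

Remark on the chemistry: the target SMILES fixes no configuration at the C8–C8 axis, so the racemate is the goal; 3-ethoxycyclobut-2-en-1-one (10) is assumed to be a purchased compound (it is otherwise made by [2+2] addition of ketene to ethoxyacetylene).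

**Route**

Step 1
Reactants: 1 apigenin
Product: 2 5,7-bis(benzyloxy)-2-[4-(benzyloxy)phenyl]chromen-4-one
Conditions: BnBr (4.5 equiv), K2CO3, Bu4NI (cat.), DMF, 80 °C
Reagents that add atoms: benzyl bromide, BrCc1ccccc1
Why: Williamson etherification, in which hot DMF with excess K2CO3 and bromide also alkylates the hydrogen-bonded 5-OH; benzyl ethers are chosen because they should pass the bases, the heat and the mild acids of the route and fall to BCl3 at the end without harm to the methyl ether.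

Step 2
Reactants: 2 5,7-bis(benzyloxy)-2-[4-(benzyloxy)phenyl]chromen-4-one
Product: 3 5,7-bis(benzyloxy)-2-[4-(benzyloxy)phenyl]-8-iodochromen-4-one
Conditions: I2, CF3CO2Ag, CH2Cl2, rt, dark
Reagents that add atoms: iodine, II
Why: Electrophilic aromatic iodination by the iodonium species from I2 and CF3CO2Ag; in fully O-alkylated 5,7-dioxygenated flavones C8 (ortho to O1 and the 7-benzyloxy group, para to the 5-benzyloxy group) reacts ahead of the more shielded C6 and of the deactivated ring B, as known for the corresponding methyl ethers.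

Step 3
Reactants: 3 5,7-bis(benzyloxy)-2-[4-(benzyloxy)phenyl]-8-iodochromen-4-one; 4 ethynyltrimethylsilane
Product: 5 5,7-bis(benzyloxy)-2-[4-(benzyloxy)phenyl]-8-[(trimethylsilyl)ethynyl]chromen-4-one
Conditions: PdCl2(PPh3)2 (5 mol %), CuI (10 mol %), Et3N, DMF, 70 °C
Reagents that add atoms: none
Why: Sonogashira coupling, for which the electron-rich iodide flanked by two ortho oxygens needs DMF at 70 °C while the slim alkyne tolerates the hindrance.

Step 4
Reactants: 5 5,7-bis(benzyloxy)-2-[4-(benzyloxy)phenyl]-8-[(trimethylsilyl)ethynyl]chromen-4-one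
Product: 6 5,7-bis(benzyloxy)-2-[4-(benzyloxy)phenyl]-8-ethynylchromen-4-one
Conditions: K2CO3 (0.2 equiv), MeOH–THF, rt
Reagents that add atoms: none
Why: Protodesilylation of the C(sp)–Si bond by catalytic methoxide, under which benzyl ethers and the pyranone are stable.

Step 5
Reactants: 6 5,7-bis(benzyloxy)-2-[4-(benzyloxy)phenyl]-8-ethynylchromen-4-one
Product: 9 5,7-bis(benzyloxy)-2-[4-(benzyloxy)phenyl]-8-[(triisopropylsilyloxy)ethynyl]chromen-4-one, via lithium acetylide 7 (not isolated), via lithium ynolate 8 (not isolated)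
Conditions: LiN(SiMe3)2, THF, −78 °C; add to t-BuOOLi (t-BuOOH, LiN(SiMe3)2, THF, −78 °C), then 0 °C; TIPSOTf, −78 → 0 °C; chromatography on Et3N-deactivated silica
Reagents that add atoms: tert-butyl hydroperoxide, CC(C)(C)OO; triisopropylsilyl trifluoromethanesulfonate, CC(C)[Si](OS(=O)(=O)C(F)(F)F)(C(C)C)C(C)C
Why: Oxidation of a lithium acetylide by the electrophilic oxygen of lithium tert-butyl peroxide to the lithium ynolate, then O-silylation with the hard and bulky silyl triflate, is a known route to (triisopropylsilyloxy)alkynes; LiN(SiMe3)2 removes only the alkyne proton, and an electron-rich 2-aryl-5,7-dialkoxychromen-4-one is a poor acceptor for the peroxide anion at or below 0 °C.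

Step 6
Reactants: 9 5,7-bis(benzyloxy)-2-[4-(benzyloxy)phenyl]-8-[(triisopropylsilyloxy)ethynyl]chromen-4-one; 10 3-ethoxycyclobut-2-en-1-one
Product: 15 8-[4-ethoxy-2-hydroxy-6-(triisopropylsilyloxy)phenyl]-5,7-bis(benzyloxy)-2-[4-(benzyloxy)phenyl]chromen-4-one, via vinylketene 11 (not isolated), via vinylcyclobutenone 12 (not isolated), via dienylketene 13 (not isolated), via cyclohexadienone 14 (not isolated)
Conditions: 10 (1.3 equiv, in portions), toluene, 80 °C, then 110 °C, Ar
Reagents that add atoms: none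
Why: Danheiser benzannulation: thermal 4π electrocyclic opening of 10 gives vinylketene 11, whose ketene C=C adds [2+2] across the triple bond of 9 to give 4-vinylcyclobutenone 12, and a second 4π opening gives dienylketene 13, which closes to cyclohexadienone 14 and enolizes to phenol 15. The closest known case is the same cascade of cyclobutenones with (triisopropylsilyloxy)alkynes, which gives resorcinol monosilyl ethers. The one new ring, ring A of unit 1, is closed by the thermal 6π electrocyclization that forms C4a–C8a after the [2+2] event has made C8–C8a and C6–C7, so the tetra-ortho-substituted biaryl bond is never made by aryl–aryl coupling. No stereocenter survives, since the sp3 carbons of 12 and 14 are lost on aromatization and the new axis forms as the racemate. The step needs the ketene carbonyl carbon to bond to the aryl-bearing alkyne carbon, and the silyloxy group secures this by making that carbon the nucleophilic β-carbon of the ynol ether, which places unit 2 between the new hydroxyl and the silyloxy group with the ethoxy group para to it. The conditions are neutral and purely thermal, so the benzyl ethers, the silyl ether and the pyranone of unit 2 should be untouched.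

Step 7
Reactants: 15 8-[4-ethoxy-2-hydroxy-6-(triisopropylsilyloxy)phenyl]-5,7-bis(benzyloxy)-2-[4-(benzyloxy)phenyl]chromen-4-one
Product: 17 8-[3-acetyl-4-ethoxy-2-hydroxy-6-(triisopropylsilyloxy)phenyl]-5,7-bis(benzyloxy)-2-[4-(benzyloxy)phenyl]chromen-4-one, via difluoroboron chelate 16 (not isolated)
Conditions: Ac2O, BF3·OEt2, CH2Cl2, 0 °C → rt; then NaOAc, aq. MeOH, 40 °C
Reagents that add atoms: acetic anhydride, CC(=O)OC(C)=O
Why: Friedel–Crafts ortho-acetylation in its Fries variant on a phloroglucinol-type phenol, in which the acyl group is delivered to the carbon between the free hydroxyl and the ethoxy group (the future C4a) and held there as the six-membered difluoroboron chelate 16, while the other free carbon is shielded by the triisopropylsilyloxy group and aryl benzyl and silyl ethers should survive a short exposure to BF3·OEt2 at 0 °C.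

Step 8
Reactants: 17 8-[3-acetyl-4-ethoxy-2-hydroxy-6-(triisopropylsilyloxy)phenyl]-5,7-bis(benzyloxy)-2-[4-(benzyloxy)phenyl]chromen-4-one; 18 4-methoxybenzoyl chloride
Product: 20 1-{3-[5,7-bis(benzyloxy)-2-(4-benzyloxyphenyl)-4-oxo-4H-chromen-8-yl]-6-ethoxy-2-hydroxy-4-(triisopropylsilyloxy)phenyl}-3-(4-methoxyphenyl)propane-1,3-dione, via dilithium phenoxide-enolate 19 (not isolated)
Conditions: LiN(SiMe3)2 (3.2 equiv), THF, −78 → −10 °C; 18 (1.05 equiv), −78 °C → rt; aq. HCl
Reagents that add atoms: none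
Why: Claisen-type C-aroylation of the dilithium phenoxide–enolate 19, the one-flask form of the Baker–Venkataraman route to 1-(2-hydroxyaryl)-1,3-diketones, in which the third equivalent of base takes up the acidic diketone and any ester formed at the hindered phenoxide would rearrange to the same diketone.

Step 9
Reactants: 20 1-{3-[5,7-bis(benzyloxy)-2-(4-benzyloxyphenyl)-4-oxo-4H-chromen-8-yl]-6-ethoxy-2-hydroxy-4-(triisopropylsilyloxy)phenyl}-3-(4-methoxyphenyl)propane-1,3-dione
Product: 22 8-[5,7-bis(benzyloxy)-2-(4-benzyloxyphenyl)-4-oxo-4H-chromen-8-yl]-5-ethoxy-2-(4-methoxyphenyl)-7-(triisopropylsilyloxy)chromen-4-one, via hemiketal 21 (not isolated)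
Conditions: TsOH·H2O (0.2 equiv), toluene, 90 °C
Reagents that add atoms: none
Why: Acid-catalysed cyclodehydration, the last stage of the Baker–Venkataraman flavone synthesis, in which the C8a hydroxyl adds 6-exo-trig to the aroyl carbonyl to give hemiketal 21 and loss of water gives the pyranone (ring C of unit 1) under conditions that should leave benzyl and triisopropylsilyl aryl ethers in place.

Step 10
Reactants: 22 8-[5,7-bis(benzyloxy)-2-(4-benzyloxyphenyl)-4-oxo-4H-chromen-8-yl]-5-ethoxy-2-(4-methoxyphenyl)-7-(triisopropylsilyloxy)chromen-4-one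
Product: 23 8-[5,7-bis(benzyloxy)-2-(4-benzyloxyphenyl)-4-oxo-4H-chromen-8-yl]-5-ethoxy-7-hydroxy-2-(4-methoxyphenyl)chromen-4-one
Conditions: Bu4NF, AcOH, THF, 0 °C
Reagents that add atoms: none
Why: Fluoride-induced cleavage of the aryl silyl ether, driven by the strong Si–F bond and buffered with AcOH so that the liberated 7-phenoxide is not kept under basic conditions.

Step 11
Reactants: 23 8-[5,7-bis(benzyloxy)-2-(4-benzyloxyphenyl)-4-oxo-4H-chromen-8-yl]-5-ethoxy-7-hydroxy-2-(4-methoxyphenyl)chromen-4-one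
Product: 24 5,7-dihydroxy-8-[5,7-dihydroxy-2-(4-hydroxyphenyl)-4-oxo-4H-chromen-8-yl]-2-(4-methoxyphenyl)chromen-4-one
Conditions: BCl3, C6HMe5, CH2Cl2, −78 → 0 °C (→ rt if the ethyl ether remains); MeOH quench
Reagents that add atoms: none
Why: Lewis acid ether cleavage, in which BCl3 removes the three benzyl groups as cations trapped by pentamethylbenzene and the 5-ethyl group by chloride attack inside the chelate with the C4 carbonyl, while the non-chelated 4'-methyl ether of unit 1 is not cleaved by BCl3 at or below room temperature.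

**Compound list**

Ar8 in the names below is the 5,7-bis(benzyloxy)-2-[4-(benzyloxy)phenyl]-4-oxo-4H-chromen-8-yl group of unit 2. Compounds 15–17, 19, 20, 22–24 are racemic at the biaryl axis; the sp3 centers of 12 and 21 are not controlled.

1 | apigenin (5,7-dihydroxy-2-(4-hydroxyphenyl)chromen-4-one) | O=c1cc(-c2ccc(O)cc2)oc2cc(O)cc(O)c12 | starting material
2 | 5,7-bis(benzyloxy)-2-[4-(benzyloxy)phenyl]chromen-4-one | O=c1cc(-c2ccc(OCc3ccccc3)cc2)oc2cc(OCc3ccccc3)cc(OCc3ccccc3)c12 | intermediate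
3 | 5,7-bis(benzyloxy)-2-[4-(benzyloxy)phenyl]-8-iodochromen-4-one | O=c1cc(-c2ccc(OCc3ccccc3)cc2)oc2c(I)c(OCc3ccccc3)cc(OCc3ccccc3)c12 | intermediate
4 | ethynyltrimethylsilane | C#C[Si](C)(C)C | starting material
5 | 5,7-bis(benzyloxy)-2-[4-(benzyloxy)phenyl]-8-[(trimethylsilyl)ethynyl]chromen-4-one | O=c1cc(-c2ccc(OCc3ccccc3)cc2)oc2c(C#C[Si](C)(C)C)c(OCc3ccccc3)cc(OCc3ccccc3)c12 | intermediate
6 | 5,7-bis(benzyloxy)-2-[4-(benzyloxy)phenyl]-8-ethynylchromen-4-one | O=c1cc(-c2ccc(OCc3ccccc3)cc2)oc2c(C#C)c(OCc3ccccc3)cc(OCc3ccccc3)c12 | intermediate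
7 | lithium acetylide of 6 (Ar8–C≡C–Li) | [Li]C#Cc1c(OCc2ccccc2)cc(OCc2ccccc2)c2c(=O)cc(-c3ccc(OCc4ccccc4)cc3)oc12 | intermediate (not isolated)
8 | lithium ynolate (Ar8–C≡C–OLi) | [Li]OC#Cc1c(OCc2ccccc2)cc(OCc2ccccc2)c2c(=O)cc(-c3ccc(OCc4ccccc4)cc3)oc12 | intermediate (not isolated)
9 | 5,7-bis(benzyloxy)-2-[4-(benzyloxy)phenyl]-8-[(triisopropylsilyloxy)ethynyl]chromen-4-one | O=c1cc(-c2ccc(OCc3ccccc3)cc2)oc2c(C#CO[Si](C(C)C)(C(C)C)C(C)C)c(OCc3ccccc3)cc(OCc3ccccc3)c12 | intermediate
10 | 3-ethoxycyclobut-2-en-1-one | CCOC1=CC(=O)C1 | starting material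
11 | 3-ethoxybuta-1,3-dien-1-one ((1-ethoxyvinyl)ketene) | C=C(OCC)C=C=O | intermediate (not isolated)
12 | 2-Ar8-4-(1-ethoxyvinyl)-3-(triisopropylsilyloxy)cyclobut-2-en-1-one | C=C(OCC)C1C(=O)C(c2c(OCc3ccccc3)cc(OCc3ccccc3)c3c(=O)cc(-c4ccc(OCc5ccccc5)cc4)oc23)=C1O[Si](C(C)C)(C(C)C)C(C)C | intermediate (not isolated)
13 | (3E)-2-Ar8-5-ethoxy-3-(triisopropylsilyloxy)hexa-1,3,5-trien-1-one | C=C(OCC)/C=C(O[Si](C(C)C)(C(C)C)C(C)C)\C(=C=O)c1c(OCc2ccccc2)cc(OCc2ccccc2)c2c(=O)cc(-c3ccc(OCc4ccccc4)cc3)oc12 | intermediate (not isolated)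
14 | 2-Ar8-5-ethoxy-3-(triisopropylsilyloxy)cyclohexa-2,4-dien-1-one | O=C1CC(OCC)=CC(O[Si](C(C)C)(C(C)C)C(C)C)=C1c1c(OCc2ccccc2)cc(OCc2ccccc2)c2c(=O)cc(-c3ccc(OCc4ccccc4)cc3)oc12 | intermediate (not isolated)
15 | 8-[4-ethoxy-2-hydroxy-6-(triisopropylsilyloxy)phenyl]-5,7-bis(benzyloxy)-2-[4-(benzyloxy)phenyl]chromen-4-one | O=c1cc(-c2ccc(OCc3ccccc3)cc2)oc2c(-c3c(O)cc(OCC)cc3O[Si](C(C)C)(C(C)C)C(C)C)c(OCc3ccccc3)cc(OCc3ccccc3)c12 | intermediate
16 | difluoroboron chelate of 17 (boron bridges the phenol oxygen and the acetyl oxygen) | CC1=[O+][B-](F)(F)Oc2c1c(OCC)cc(O[Si](C(C)C)(C(C)C)C(C)C)c2-c1c(OCc2ccccc2)cc(OCc2ccccc2)c2c(=O)cc(-c3ccc(OCc4ccccc4)cc3)oc12 | intermediate (not isolated)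
17 | 8-[3-acetyl-4-ethoxy-2-hydroxy-6-(triisopropylsilyloxy)phenyl]-5,7-bis(benzyloxy)-2-[4-(benzyloxy)phenyl]chromen-4-one | O=c1cc(-c2ccc(OCc3ccccc3)cc2)oc2c(-c3c(O)c(C(C)=O)c(OCC)cc3O[Si](C(C)C)(C(C)C)C(C)C)c(OCc3ccccc3)cc(OCc3ccccc3)c12 | intermediate
18 | 4-methoxybenzoyl chloride | COc1ccc(C(=O)Cl)cc1 | starting material
19 | dilithium phenoxide–enolate of 17 | C=C(O[Li])c1c(O[Li])c(-c2c(OCc3ccccc3)cc(OCc3ccccc3)c3c(=O)cc(-c4ccc(OCc5ccccc5)cc4)oc23)c(O[Si](C(C)C)(C(C)C)C(C)C)cc1OCC | intermediate (not isolated)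
20 | 1-[3-Ar8-6-ethoxy-2-hydroxy-4-(triisopropylsilyloxy)phenyl]-3-(4-methoxyphenyl)propane-1,3-dione | COc1ccc(C(=O)CC(=O)c2c(O)c(-c3c(OCc4ccccc4)cc(OCc4ccccc4)c4c(=O)cc(-c5ccc(OCc6ccccc6)cc5)oc34)c(O[Si](C(C)C)(C(C)C)C(C)C)cc2OCC)cc1 | intermediate
21 | 8-Ar8-5-ethoxy-2-hydroxy-2-(4-methoxyphenyl)-7-(triisopropylsilyloxy)chroman-4-one (cyclic hemiketal) | COc1ccc(C2(O)CC(=O)c3c(OCC)cc(O[Si](C(C)C)(C(C)C)C(C)C)c(-c4c(OCc5ccccc5)cc(OCc5ccccc5)c5c(=O)cc(-c6ccc(OCc7ccccc7)cc6)oc45)c3O2)cc1 | intermediate (not isolated)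
22 | 8-Ar8-5-ethoxy-2-(4-methoxyphenyl)-7-(triisopropylsilyloxy)chromen-4-one | COc1ccc(-c2cc(=O)c3c(OCC)cc(O[Si](C(C)C)(C(C)C)C(C)C)c(-c4c(OCc5ccccc5)cc(OCc5ccccc5)c5c(=O)cc(-c6ccc(OCc7ccccc7)cc6)oc45)c3o2)cc1 | intermediate
23 | 8-Ar8-5-ethoxy-7-hydroxy-2-(4-methoxyphenyl)chromen-4-one | COc1ccc(-c2cc(=O)c3c(OCC)cc(O)c(-c4c(OCc5ccccc5)cc(OCc5ccccc5)c5c(=O)cc(-c6ccc(OCc7ccccc7)cc6)oc45)c3o2)cc1 | intermediate
24 | 5,7-dihydroxy-8-[5,7-dihydroxy-2-(4-hydroxyphenyl)-4-oxo-4H-chromen-8-yl]-2-(4-methoxyphenyl)chromen-4-one (CNP0322111.0) | COc1ccc(-c2cc(=O)c3c(O)cc(O)c(-c4c(O)cc(O)c5c(=O)cc(-c6ccc(O)cc6)oc45)c3o2)cc1 | target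

**Count and risks**

Total step count: 11. Longest linear sequence: 11 steps (apigenin 1 to target 24).

Steps most likely to fail:

1. Step 6. The [2+2] addition may be too slow because the two ortho substituents of unit 2 shield the triple bond. Then 1,3-migration of silicon from oxygen to carbon in the ynol ether, oligomerization of the vinylketene, or acylation of the product phenol by the ketene would take over, and a share of reversed [2+2] regiochemistry is also possible. The fallback makes the biaryl bond by cross-coupling; it sets out from iodide 3 and comes back at target 24. Commercial acacetin (5,7-dihydroxy-2-(4-methoxyphenyl)chromen-4-one, COc1ccc(-c2cc(=O)c3c(O)cc(O)cc3o2)cc1) is benzylated (BnBr, K2CO3, DMF, 80 °C) to 5,7-bis(benzyloxy)-2-(4-methoxyphenyl)chromen-4-one F1. F1 is iodinated at C8 (I2, CF3CO2Ag, CH2Cl2) to the 8-iodide F2, and Miyaura borylation (B2pin2, PdCl2(dppf), KOAc, dioxane, 90 °C) gives the 8-pinacolboronate F3. Suzuki–Miyaura coupling of F3 with 3 (Pd2(dba)3, SPhos, K3PO4, toluene–water, 100 °C) should give the pentabenzyl 8,8-linked biflavone F4. BCl3 with pentamethylbenzene (CH2Cl2, −78 → 0 °C) then removes the five benzyl groups and gives 24.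

2. Step 5. The acetylide, the peroxide anion or the ynolate may attack the pyranone of a second molecule (conjugate addition at C2 or addition at C4), or oxygen transfer may stay incomplete. The fallback reaches the ynolate by rearrangement instead of oxidation; it sets out from iodide 3 and comes back at ynolate 8, which is silylated to 9 as in step 5. Palladium-catalysed methoxycarbonylation of 3 (Pd(OAc)2, dppf, CO, MeOH, Et3N, DMF, 70 °C) gives methyl 5,7-bis(benzyloxy)-2-[4-(benzyloxy)phenyl]-4-oxo-4H-chromene-8-carboxylate F5. Kowalski ester homologation follows: LiCHBr2 (CH2Br2, lithium 2,2,6,6-tetramethylpiperidide, THF, −78 °C) converts F5 into the 8-(dibromoacetyl)flavone F6. Its lithium enolate (LiN(SiMe3)2), on bromine–lithium exchange with n-BuLi (−78 → 0 °C), rearranges by 1,2-aryl shift to 8.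

3. Step 7. The Lewis acid and the hydrogen fluoride set free may remove the peri benzyl ether of unit 2 or the silyl ether, or acetylation may go to the carbon between the ethoxy and silyloxy groups. The fallback avoids Lewis acids; it sets out from phenol 15 and comes back at acetophenone 17. Casnati–Skattebøl ortho-formylation (MgCl2, Et3N, paraformaldehyde, MeCN, reflux) puts the aldehyde only beside the free hydroxyl and gives 8-[4-ethoxy-3-formyl-2-hydroxy-6-(triisopropylsilyloxy)phenyl]-5,7-bis(benzyloxy)-2-[4-(benzyloxy)phenyl]chromen-4-one F7. Aldehyde-selective methyl addition (MeTi(OiPr)3, THF, −40 → 0 °C) gives the 1-hydroxyethyl compound F8 as a mixture of diastereomers, and MnO2 (CH2Cl2, rt) oxidizes the benzylic alcohol to 17.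

**Further compounds**

F1 | step 6 | 5,7-bis(benzyloxy)-2-(4-methoxyphenyl)chromen-4-one | COc1ccc(-c2cc(=O)c3c(OCc4ccccc4)cc(OCc4ccccc4)cc3o2)cc1
F2 | step 6 | 5,7-bis(benzyloxy)-8-iodo-2-(4-methoxyphenyl)chromen-4-one | COc1ccc(-c2cc(=O)c3c(OCc4ccccc4)cc(OCc4ccccc4)c(I)c3o2)cc1
F3 | step 6 | 5,7-bis(benzyloxy)-2-(4-methoxyphenyl)-8-(4,4,5,5-tetramethyl-1,3,2-dioxaborolan-2-yl)chromen-4-one | COc1ccc(-c2cc(=O)c3c(OCc4ccccc4)cc(OCc4ccccc4)c(B4OC(C)(C)C(C)(C)O4)c3o2)cc1
F4 | step 6 | 5,7-bis(benzyloxy)-8-[5,7-bis(benzyloxy)-2-(4-benzyloxyphenyl)-4-oxo-4H-chromen-8-yl]-2-(4-methoxyphenyl)chromen-4-one | COc1ccc(-c2cc(=O)c3c(OCc4ccccc4)cc(OCc4ccccc4)c(-c4c(OCc5ccccc5)cc(OCc5ccccc5)c5c(=O)cc(-c6ccc(OCc7ccccc7)cc6)oc45)c3o2)cc1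
F5 | step 5 | methyl 5,7-bis(benzyloxy)-2-[4-(benzyloxy)phenyl]-4-oxo-4H-chromene-8-carboxylate | COC(=O)c1c(OCc2ccccc2)cc(OCc2ccccc2)c2c(=O)cc(-c3ccc(OCc4ccccc4)cc3)oc12
F6 | step 5 | 5,7-bis(benzyloxy)-2-[4-(benzyloxy)phenyl]-8-(dibromoacetyl)chromen-4-one | O=C(C(Br)Br)c1c(OCc2ccccc2)cc(OCc2ccccc2)c2c(=O)cc(-c3ccc(OCc4ccccc4)cc3)oc12
F7 | step 7 | 8-[4-ethoxy-3-formyl-2-hydroxy-6-(triisopropylsilyloxy)phenyl]-5,7-bis(benzyloxy)-2-[4-(benzyloxy)phenyl]chromen-4-one | O=Cc1c(O)c(-c2c(OCc3ccccc3)cc(OCc3ccccc3)c3c(=O)cc(-c4ccc(OCc5ccccc5)cc4)oc23)c(O[Si](C(C)C)(C(C)C)C(C)C)cc1OCC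
F8 | step 7 | 8-[4-ethoxy-2-hydroxy-3-(1-hydroxyethyl)-6-(triisopropylsilyloxy)phenyl]-5,7-bis(benzyloxy)-2-[4-(benzyloxy)phenyl]chromen-4-one | CC(O)c1c(O)c(-c2c(OCc3ccccc3)cc(OCc3ccccc3)c3c(=O)cc(-c4ccc(OCc5ccccc5)cc4)oc23)c(O[Si](C(C)C)(C(C)C)C(C)C)cc1OCC
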